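The summer run, charged with half the coupling partner of the winter flask, was tabled first at the meeting. It shows mono adduct falling, from 73.4% at 2.00 d to 64.7% at 4.00 d, while the winter flask, followed so far to 20.0 h, read 77.8% and then 79.1% at its last two readings.

the same everywhere: substrate 0.50 M
- winter: coupling partner 3 equiv; the very flask that is asked about, followed so far
- summer: coupling partner 1.5 equiv; run made earlier
- flask: coupling partner 3.00 equiv; time 4.0 d

winter run (percent of the substrate charged): time / h: mono adduct / % = 4.00: 47.7; 8.00: 66.5; 12.0: 75.1; 15.0: 77.8; 20.0: 79.1

summer run (percent of the substrate charged): time / d: mono adduct / % = 0.333: 41.0; 0.625: 59.1; 1.04: 67.1; 2.00: 73.4; 4.00: 64.7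

(scatter of a reading: 1 percentage point)

- what was read earlier has a scatter of 1 percentage point, one standard deviation
- a reading or a percentage of mono adduct counts all its forms, free or not

1. equivalents of coupling partner to substrate, everything else as given, that leave most mono adduct at 4.0 d
2. the amount of mono adduct then, in percent of the substrate charged
3. the amount of mono adduct with the amounts as given

The chemist minding the flask proposed to work from those last two summer readings. As a reading with their scatter, they give 0.0435 /d, and she called this the drain: the fraction of the substrate charged that mono adduct loses per day, counted as a fixed amount per day, which the trade calls zero-order.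

She then set the zero of her scale, the supposed case in which the drain is the same at either charge of coupling partner. The winter flask would then slide from its last reading of 79.1% at the summer drain to 65.3% at 4.0 d.

A colleague objected that the winter flask was charged with twice the coupling partner of the summer run. She therefore assumed a doubled drain and committed to 51.5% as her own figure.

The author of the forecast then gave 40% for the flask as charged, and 67% at a best charge of 1.3 equiv, arguing that “Fewer equivalents slow formation but also slow loss”. That 40% stands below her figure, and the minutes record both.

The simulated flask gives 49.1% as charged, and 65.3% at a best charge of 1.48 equiv.

    coupling partner + mono adduct → bis adduct (k = 0.170 /M/h)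
    coupling partner + bis adduct → tris adduct (k = 0.0150 /M/h)
    substrate + coupling partner → mono adduct (k = 0.130 /M/h)
    crystals ⇌ mono adduct, rate k4*(cs4 - [mono adduct]) while solid is left; crystals form when [mono adduct] > cs4 (solubility = 8.80 mM, k = 7.80 /h)
    mono adduct → over-reaction product (k = 0.130 /h)

Between 2.00 d and 4.00 d the winter flask went from 71.3% to 49.1% of mono adduct, of which 47.4% was crystals at the end. That is a drain of 0.111 /d, or 2.55 times the summer drain. The same flask can be carried further at this drain, to its reading at 10 d. The line reaches zero at 8.42 d, earlier than that reading. The flask read at 10 d holds 0% of mono adduct.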